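Seconds to a fixed amount of target are the unit in which to compare these flasks, and their logarithms give the orders.

| flask | starting material | reagent | target | time |
|---|---|---|---|---|
| epsilon | 0.400 M | 1.00 M |  |  |
| theta | 0.200 M | 0.800 M |  |  |
| gamma | 0.400 M | 3.00 M |  |  |
| alpha | 0.200 M | 1.00 M |  |  |
| delta | 0.400 M | 1.00 M | 0.120 M | 130 s |

| run | time / s | [target] / M |
|---|---|---|
| epsilon run | 22 | 0.002 |
| epsilon run | 43 | 0.041 |
| epsilon run | 65 | 0.104 |
| epsilon run | 87 | 0.157 |
| epsilon run | 110 | 0.191 |
| epsilon run | 130 | 0.197 |
| theta run | 22 | 0.004 |
| theta run | 43 | 0.005 |
| theta run | 65 | 0.011 |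
| theta run | 87 | 0.033 |
| theta run | 110 | 0.050 |
| theta run | 130 | 0.055 |
| gamma run | 22 | 0.063 |
| gamma run | 43 | 0.171 |
| gamma run | 65 | 0.182 |
| gamma run | 87 | 0.182 |
| gamma run | 110 | 0.183 |
| gamma run | 130 | 0.168 |
| alpha run | 22 | 0.002 |
| alpha run | 43 | 0.004 |
| alpha run | 65 | 0.032 |
| alpha run | 87 | 0.040 |
| alpha run | 110 | 0.057 |
| alpha run | 130 | 0.067 |

(each reading ± 0.004 M)

- Overall: starting material + reagent -> target.
- Constant volume, constant temperature.
- "The second partner" is reagent.
- An order is taken over about fifteen percent of the charge, up and down.
- A share of target counts the target that was charged too.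

- reaction order in [starting material] at the outset, round the charge of the epsilon run, defined at two percent of the starting material turned into target (one fixed amount of target, the same in the runs compared)
- reaction order in [reagent] at the outset, round the charge of the epsilon run, defined at two percent of the starting material turned into target
- target in the delta run at 130 s, as a share of the starting material charged

Alpha, with half the starting material of epsilon, shows 0.040 M at 87 s, and epsilon shows 0.041 M at 43 s, the same amount within the scatter of 0.004 M. That gives you 1.02. Call this the clock order, an apparent reaction order: with the charge of the other partner held fixed, the logarithm of the ratio of the times to one amount of target over the logarithm of the ratio of the charges of the species varied.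

For [reagent], take the gamma reading of 0.063 M at 22 s. Interpolated between its readings, epsilon reaches that amount at 50.7 s, so the clock order in [reagent] is 0.760. Both are readings taken beyond the two percent asked about, and they carry the scatter.

The forecast gave 1.2 in [starting material], higher than your clock order, then 0.8 in [reagent] and 75 % for delta, holding that “the seed should remove the lag”.

The flask gives 0.96 in [starting material], 0.81 in [reagent] and 79.4 % for delta, against your clock orders of 1.02 and 0.760.

    starting material + reagent → intermediate (0.01120 L mol⁻¹ s⁻¹)
    intermediate → target (0.003240 s⁻¹)
    starting material + reagent + target → 2 target (0.2910 L² mol⁻² s⁻¹)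
    target → decomposed product (0.003610 s⁻¹)

A power-law fit over all runs puts its best order in [starting material] at 2.3, higher than the outset order of 0.96. Now take the clock orders to theta. Scaling the epsilon rate of 8.9 × 10⁻⁴ M s⁻¹, taken where two percent of the epsilon starting material has turned, by the charge ratios raised to 1.02 and 0.760 gives 3.73 × 10⁻⁴ M s⁻¹. The theta rate at that same amount of target is 3.9 × 10⁻⁴ M s⁻¹.

All runs are simulated on assumed constants, and the scatter is random.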